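The vessel was closed, stirred and isothermal, and the curve I wanted from it was that of the complex with one exchanged on Thursday's.

| setting | blue | violet | Tuesday's | Thursday's | Monday's |
|---|---|---|---|---|---|
| starting complex | 0.050 M | 0.050 M | 0.050 M | 0.050 M | 0.050 M |
| incoming ligand | 0.017 M | 0.14 M | 0.0250 M | 0.0500 M | 0.200 M |
| leaving ligand | 0.050 M | 0.050 M | 0.0500 M | 0.0500 M | 0.0500 M |
| protic impurity | 0.025 M | 0.025 M | 0.0250 M | 0.0250 M | 0.0250 M |
| remark | run made earlier | run made earlier |  |  |  |
| time |  |  | 10 min | 10 min | 10 min |

- blue (time / min: complex with one exchanged / %, complex with four exchanged / %, starting complex / %): 1.00: 12.6, 0, 55.2; 2.00: 6.7, 0, 42.1; 3.00: 4.0, 0.1, 33.6; 4.00: 2.4, 0.7, 29.4; 5.00: 1.1, 0.6, 25.6; 6.00: 0.7, 0, 23.5; 8.00: 0.6, 0, 20.4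
- violet (time / min: complex with one exchanged / %, complex with four exchanged / %, starting complex / %): 0.500: 9.0, 8.9, 8.4; 0.833: 3.6, 16.1, 5.2; 1.33: 2.4, 22.6, 1.5; 2.00: 0.5, 27.6, 1.6; 3.00: 0.6, 30.2, 1.3; 5.00: 0.1, 31.8, 1.3; 8.00: 0, 32.1, 1.2

(each reading ± 0.5 percentage points)

- which of these holds the largest part of the starting complex at the end of Tuesday's (complex with one exchanged / starting complex / complex with four exchanged / complex with three exchanged / complex with two exchanged)
- which of these holds the largest part of the starting complex at the end of Thursday's (complex with one exchanged / starting complex / complex with four exchanged / complex with three exchanged / complex with two exchanged)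
- which of these holds the largest part of the starting complex at the end of Monday's (complex with one exchanged / starting complex / complex with four exchanged / complex with three exchanged / complex with two exchanged)
- complex with one exchanged at the end of Thursday's, in percent of the starting complex charged



In the blue run that complex fell from 12.6% at 1.00 min to 2.4% at 4.00 min. I wanted its rate of loss divided by its amount, so I took the logarithm of the ratio of these two readings over the minutes between them and got the tail constant λ = 0.553 min⁻¹, a reading of the fraction lost per minute, which is a half-life of 1.25 min.

I then drew Thursday's curve in order. For the start, the violet run's starting complex fell to 8.4% in 0.500 min. Scaled to 0.0500 M of incoming ligand, this gave a rough pseudo-first-order constant k′ = 1.77 min⁻¹, so the curve rose steeply from zero. For the knee, the ligand was charged level with the starting complex, so I let k′ serve for the ligand too: 3 lifetimes, 1.70 min, left about 4.98% of it. That was earlier than the blue reading at 2.00 min, so I took that reading, 6.7%, as the head of the tail. For the level, λ carried this to 0.0805% at 10 min, against a scatter of 0.5 percentage points.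

The forecast gave complex with two exchanged, complex with two exchanged, complex with four exchanged and 0.3%, calling this complex “a short-lived intermediate”; its figure stood above my 0.0805%.

The flask gave starting complex, complex with two exchanged, complex with four exchanged and 0.0680%. The forecast failed on Tuesday's, where the starting complex, 17.5%, stood above the complex with two exchanged, 10.7%.

    starting complex + incoming ligand → leaving ligand + complex with one exchanged (k = 65.4 M⁻¹ min⁻¹)
    complex with one exchanged + incoming ligand → leaving ligand + complex with two exchanged (k = 120 M⁻¹ min⁻¹)
    complex with two exchanged + incoming ligand → leaving ligand + complex with three exchanged (k = 23.5 M⁻¹ min⁻¹)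
    complex with three exchanged + incoming ligand → leaving ligand + complex with four exchanged (k = 36.5 M⁻¹ min⁻¹)
    complex with one exchanged → side product (k = 0.608 min⁻¹)
    starting complex ⇌ dormant form (K = 2.80, k = 0.309 min⁻¹)
    protic impurity + incoming ligand → quenched reagent (k = 4.78 M⁻¹ min⁻¹)

On Thursday's the incoming ligand was down to 0.29% of its charge at 2.5 min. With the step to the side product struck out, the complex with one exchanged ended at 22.8% instead of 0.0680%, so that step is the largest single effect on the tail. Read at 2.5 min, the neighbour flask with Thursday's charges gets 5.08% from λ; the computed amount is 6.34%.

The runs were generated by integration for substances that don't exist.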